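The route rests on disconnecting ring C at C1'–C5' together with a lactone bond between the C5' oxygen and the future C2. The key step exploits one feature of ring C: on quaternary C1' the C5' hydroxyl and C2 are cis, so oxygen and C2 can be tied into a cis-fused β-lactone. A nucleophile-catalysed aldol-lactonization of an open-chain aldehyde acid (silyloxy group at C3', gem-dimethyl C2', α-methyl acid) forms C1'–C5', ring C, the lactone and both stereocentres in one operation. The lactone carbonyl then becomes C2: MeLi opening, enolate alkenylation with a ring B triflate (C1–C8a) and Barbier closure of ring A (C2–C3) finish the skeleton.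

Key step: step 8

Remark 1: locants are those of the target (decalin C1–C8a, cyclopentane C1'–C5'); β is the face of the C4a methyl group, α the opposite face.
Remark 2: C2 of the open-chain acids 6–17 is carried as both epimers (SMILES leave it undefined); the ammonium enolate of step 8 erases this centre.
Remark 3: the (R)-configured phosphoric acid is assumed to give the (4R)-carbinol in step 5; if the sense is opposite, its enantiomer is used.
Remark 4: the acid is carried as its tert-butyl ester from step 3 to step 6, because a free γ-hydroxy acid or a small ester would close to the γ-lactone after step 5.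

Step 1
Reactants: 1 3-methylbut-2-en-1-ol; 2 propanoyl chloride
Product: 3 3-methylbut-2-en-1-yl propanoate
Conditions: Et3N, DMAP (cat.), CH2Cl2, 0 °C
Reagents that add atoms: none
Why: Acylation of a primary allylic alcohol by an acid chloride (esterification) is routine and creates no stereocentre.

Step 2
Reactants: 3 3-methylbut-2-en-1-yl propanoate
Product: 6 2,3,3-trimethylpent-4-enoic acid (racemic), via silyl ketene acetal 4 (not isolated), via trimethylsilyl ester 5 (not isolated)
Conditions: LiN(iPr)2, THF, −78 °C; Me3SiCl, −78 → 60 °C; then 1 M HCl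
Reagents that add atoms: none
Why: In the Ireland–Claisen rearrangement the silyl ketene acetal 4 should shift through a chair-like [3,3] transition state onto the dimethyl-substituted alkene terminus, which forges the future C1'–C2' bond with quaternary C2' and leaves an α-methyl centre whose configuration does not matter.

Step 3
Reactants: 6 2,3,3-trimethylpent-4-enoic acid
Product: 7 tert-butyl 2,3,3-trimethylpent-4-enoate
Conditions: tert-butyl 2,2,2-trichloroacetimidate, BF3·OEt2 (cat.), cyclohexane/CH2Cl2, rt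
Reagents that add atoms: tert-butyl 2,2,2-trichloroacetimidate, CC(C)(C)OC(=N)C(Cl)(Cl)Cl
Why: Imidate tert-butylation passes through the tert-butyl cation, so the hindered carboxyl carbon need not be attacked, and the bulky ester should not close onto the hydroxyl made in step 5.

Step 4
Reactants: 7 tert-butyl 2,3,3-trimethylpent-4-enoate
Product: 9 tert-butyl 2,3,3-trimethyl-4-oxobutanoate, via ozonide 8 (not isolated)
Conditions: O3, CH2Cl2, −78 °C; then PPh3, −78 °C → rt
Reagents that add atoms: ozone, [O-][O+]=O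
Why: Ozonolysis with reductive work-up cleaves the only alkene to a neopentyl aldehyde that has no α-hydrogen and therefore cannot enolise.

Step 5
Reactants: 9 tert-butyl 2,3,3-trimethyl-4-oxobutanoate; 10 allylboronic acid pinacol ester
Product: 12 tert-butyl (4R)-4-hydroxy-2,3,3-trimethylhept-6-enoate, via borate ester 11 (not isolated)
Conditions: (R)-3,3'-bis(2,4,6-triisopropylphenyl)-1,1'-binaphthyl-2,2'-diyl hydrogen phosphate (5 mol %), toluene, −30 °C; aqueous work-up
Reagents that add atoms: none
Why: In this Brønsted acid-catalysed allylboration the chiral phosphoric acid activates the boronate in a closed six-membered chair transition state and selects the aldehyde face, so the future C3' is set (R) by the catalyst while the remote α-methyl centre has no say.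

Step 6
Reactants: 12 tert-butyl (4R)-4-hydroxy-2,3,3-trimethylhept-6-enoate
Product: 15 (4R)-4-[(tert-butyldimethylsilyl)oxy]-2,3,3-trimethylhept-6-enoic acid, via silyl ether tert-butyl ester 13 (not isolated), via silyl ester 14 (not isolated)
Conditions: TBSOTf (3 equiv), 2,6-lutidine, CH2Cl2, −78 °C → rt; then K2CO3, MeOH/H2O, 0 °C; acidify to pH 4
Reagents that add atoms: tert-butyldimethylsilyl trifluoromethanesulfonate, CC(C)(C)[Si](C)(C)OS(=O)(=O)C(F)(F)F
Why: The silyl triflate should first silylate the hindered carbinol and then, on warming, turn the tert-butyl ester into the silyl ester with loss of isobutene (silyl triflate-mediated ester dealkylation), after which mild methanolysis frees the acid without a lactonisable hydroxy acid ever being present.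

Step 7
Reactants: 15 (4R)-4-[(tert-butyldimethylsilyl)oxy]-2,3,3-trimethylhept-6-enoic acid
Product: 17 (4R)-4-[(tert-butyldimethylsilyl)oxy]-2,3,3-trimethyl-6-oxohexanoic acid, via ozonide 16 (not isolated)
Conditions: O3, CH2Cl2, −78 °C; then PPh3, −78 °C → rt
Reagents that add atoms: ozone, [O-][O+]=O
Why: Ozonolysis with a neutral phosphine work-up turns the terminal alkene into the future C5' aldehyde and leaves the base-sensitive β-silyloxy aldehyde and the free acid intact.

Step 8
Reactants: 17 (4R)-4-[(tert-butyldimethylsilyl)oxy]-2,3,3-trimethyl-6-oxohexanoic acid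
Product: 21 (1S,3R,5R)-3-[(tert-butyldimethylsilyl)oxy]-1,2,2-trimethyl-6-oxabicyclo[3.2.0]heptan-7-one, via acyloxypyridinium salt 18 (not isolated), via ammonium enolate 19 (not isolated), via ammonium aldolate 20 (not isolated)
Conditions: 2-chloro-1-methylpyridinium iodide (3 equiv), O-trimethylsilylquinidine (0.2–1.0 equiv), iPr2NEt (4 equiv), MeCN, 25 °C, slow addition of 17
Reagents that add atoms: none
Why: In this nucleophile-catalysed aldol-lactonization the pyridinium salt turns the acid into the acyloxypyridinium 18, and base and O-trimethylsilylquinidine convert it (through the ketene or the acylammonium ion) into the ammonium enolate 19, in which both C2 epimers of 17 converge. The enolate carbon C1' should add to the tethered aldehyde in a 5-exo-trig closure of ring C, and the aldolate 20 then attacks the acylammonium carbon (future C2) in a 4-exo-trig closure that forms the β-lactone and returns the catalyst. The closest known reaction type is the cinchona alkaloid-catalysed intramolecular aldol-lactonization of aldehyde acids, including α-branched acids that give a quaternary α-carbon. The cis fusion, that is the cis relation of the C5' oxygen and C2 on C1', is enforced by the four-membered ring, while the absolute configuration of C1' and C5' is set by the enolate face that the quinidine-derived ammonium group leaves open. The step needs this pair to form anti to the C3' silyloxy group, which the catalyst should provide and the substrate should reinforce, because the bulky silyloxy group next to the gem-dimethyl carbon takes a pseudo-equatorial position and keeps the aldehyde on the opposite face. Intermolecular aldol reaction is held back by slow addition and by the gem-dimethyl group, which favours ring closure.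

Step 9
Reactants: 21 (1S,3R,5R)-3-[(tert-butyldimethylsilyl)oxy]-1,2,2-trimethyl-6-oxabicyclo[3.2.0]heptan-7-one
Product: 22 (1S,3R,5R)-3-hydroxy-1,2,2-trimethyl-6-oxabicyclo[3.2.0]heptan-7-one
Conditions: 48 % aq. HF, MeCN, 0 °C → rt
Reagents that add atoms: none
Why: Acidic fluoride desilylation should free the C3' hydroxyl while the β-lactone, which tolerates acid but not basic fluoride, survives.

Step 10
Reactants: 22 (1S,3R,5R)-3-hydroxy-1,2,2-trimethyl-6-oxabicyclo[3.2.0]heptan-7-one
Product: 24 (1S,3S,5R)-3-bromo-1,2,2-trimethyl-6-oxabicyclo[3.2.0]heptan-7-one, via triflate 23 (not isolated)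
Conditions: Tf2O, pyridine, CH2Cl2, −30 °C; then n-Bu4NBr, −30 °C → rt
Reagents that add atoms: tetrabutylammonium bromide, CCCC[N+](CCCC)(CCCC)CCCC.[Br-]
Why: Triflation followed by SN2 displacement with soluble bromide should invert C3' and place bromine cis to the lactone oxygen, the low temperature and the weakly ionising medium disfavouring ionisation of the neopentylic triflate.

Step 11
Reactants: 24 (1S,3S,5R)-3-bromo-1,2,2-trimethyl-6-oxabicyclo[3.2.0]heptan-7-one
Product: 25 1-[(1S,3S,5R)-3-bromo-5-hydroxy-1,2,2-trimethylcyclopentyl]ethan-1-one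
Conditions: MeLi (1.1 equiv), THF, −78 °C; aq. NH4Cl at −78 °C
Reagents that add atoms: methyllithium, [Li]C
Why: In this acyl substitution MeLi attacks the strained lactone carbonyl (future C2), the tetrahedral intermediate collapses with release of ring strain, and the resulting methyl ketone next to quaternary C1' should resist a second addition at −78 °C.

Step 12
Reactants: 25 1-[(1S,3S,5R)-3-bromo-5-hydroxy-1,2,2-trimethylcyclopentyl]ethan-1-one
Product: 26 1-[(1S,3S,5R)-3-bromo-5-[(tert-butyldimethylsilyl)oxy]-1,2,2-trimethylcyclopentyl]ethan-1-one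
Conditions: TBSOTf (1.2 equiv), 2,6-lutidine, CH2Cl2, −78 → 0 °C
Reagents that add atoms: tert-butyldimethylsilyl trifluoromethanesulfonate, CC(C)(C)[Si](C)(C)OS(=O)(=O)C(F)(F)F
Why: Silyl ether formation at the C5' hydroxyl masks the β-hydroxy ketone against retro-aldol cleavage in the basic steps that follow.

Step 13
Reactants: 27 2-methylcyclohexane-1,3-dione; 28 3-bromoprop-1-ene
Product: 29 2-methyl-2-(prop-2-en-1-yl)cyclohexane-1,3-dione
Conditions: 1 M NaOH (aq), rt
Reagents that add atoms: none
Why: C-Alkylation of the stabilised 1,3-diketone enolate with an allylic halide (enolate alkylation) should give the prochiral dione that carries the future C4a with its methyl group and the C4–C3 chain.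

Step 14
Reactants: 29 2-methyl-2-(prop-2-en-1-yl)cyclohexane-1,3-dione
Product: 30 (2S,3S)-3-hydroxy-2-methyl-2-(prop-2-en-1-yl)cyclohexan-1-one
Conditions: baker's yeast, sucrose, H2O, 30 °C
Reagents that add atoms: none
Why: This enzymatic desymmetrising reduction is a well-established transformation of this dione, and by reducing one enantiotopic carbonyl from the face anti to the allyl group it sets C4a and C5 together, with the hydroxyl trans to the methyl group.

Step 15
Reactants: 30 (2S,3S)-3-hydroxy-2-methyl-2-(prop-2-en-1-yl)cyclohexan-1-one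
Product: 32 (2R,3R)-3-bromo-2-methyl-2-(prop-2-en-1-yl)cyclohexan-1-one, via triflate 31 (not isolated)
Conditions: Tf2O, pyridine, CH2Cl2, −30 °C; then n-Bu4NBr, −30 °C → rt
Reagents that add atoms: tetrabutylammonium bromide, CCCC[N+](CCCC)(CCCC)CCCC.[Br-]
Why: Triflation and SN2 displacement by bromide should invert C5 and place bromine cis to the C4a methyl group, since quaternary C4a bars β-elimination towards the carbonyl and the electron-withdrawing ketone disfavours ionisation.

Step 16
Reactants: 32 (2R,3R)-3-bromo-2-methyl-2-(prop-2-en-1-yl)cyclohexan-1-one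
Product: 33 (5R,6R)-5-bromo-6-methyl-6-(prop-2-en-1-yl)cyclohex-1-en-1-yl trifluoromethanesulfonate
Conditions: KN(SiMe3)2, THF, −78 °C; PhNTf2, −78 → 0 °C
Reagents that add atoms: N-phenylbis(trifluoromethanesulfonimide), O=S(=O)(N(c1ccccc1)S(=O)(=O)C(F)(F)F)C(F)(F)F
Why: Deprotonation can occur only at C8 because C4a is quaternary, so O-triflation of the enolate (enol triflate formation) fixes the C8=C8a double bond regiospecifically.

Step 17
Reactants: 33 (5R,6R)-5-bromo-6-methyl-6-(prop-2-en-1-yl)cyclohex-1-en-1-yl trifluoromethanesulfonate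
Product: 36 2-[(1R,6R)-6-bromo-1-methyl-2-(trifluoromethanesulfonyloxy)cyclohex-2-en-1-yl]ethan-1-ol, via ozonide 34 (not isolated), via aldehyde 35 (not isolated)
Conditions: O3, CH2Cl2, −78 °C (stopped when the terminal alkene is consumed); then NaBH4, MeOH, −78 → 0 °C
Reagents that add atoms: ozone, [O-][O+]=O
Why: Ozonolysis should be chemoselective for the electron-rich terminal alkene over the electron-poor, hindered enol triflate, and borohydride reduction of the ozonide gives the primary alcohol at C3.

Step 18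
Reactants: 36 2-[(1R,6R)-6-bromo-1-methyl-2-(trifluoromethanesulfonyloxy)cyclohex-2-en-1-yl]ethan-1-ol
Product: 37 (5R,6R)-5-bromo-6-methyl-6-[2-(triethylsilyloxy)ethyl]cyclohex-1-en-1-yl trifluoromethanesulfonate
Conditions: Et3SiCl, imidazole, CH2Cl2, 0 °C
Reagents that add atoms: chlorotriethylsilane, CC[Si](Cl)(CC)CC
Why: Silyl ether formation gives a primary triethylsilyl ether that can later be cleaved in the presence of the hindered secondary TBS ether.

Step 19
Reactants: 26 1-[(1S,3S,5R)-3-bromo-5-[(tert-butyldimethylsilyl)oxy]-1,2,2-trimethylcyclopentyl]ethan-1-one; 37 (5R,6R)-5-bromo-6-methyl-6-[2-(triethylsilyloxy)ethyl]cyclohex-1-en-1-yl trifluoromethanesulfonate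
Product: 38 1-[(1S,3S,5R)-3-bromo-5-[(tert-butyldimethylsilyl)oxy]-1,2,2-trimethylcyclopentyl]-2-{(5R,6R)-5-bromo-6-methyl-6-[2-(triethylsilyloxy)ethyl]cyclohex-1-en-1-yl}ethan-1-one
Conditions: LiN(SiMe3)2 (2.2 equiv), Pd2(dba)3 (2.5 mol %), 2-dicyclohexylphosphino-2',4',6'-triisopropylbiphenyl (6 mol %), THF, 50 °C
Reagents that add atoms: none
Why: In this palladium-catalysed α-alkenylation of a ketone enolate the lithium enolate of 26, which can form only on the methyl group, should couple with the alkenyl triflate at zerovalent palladium (oxidative addition, transmetalation, reductive elimination) to form C1–C8a, and protonation of the product enolate at C1 keeps the ketone β,γ-unsaturated.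

Step 20
Reactants: 38 union ketone
Product: 39 1-[(1S,3S,5R)-3-bromo-5-[(tert-butyldimethylsilyl)oxy]-1,2,2-trimethylcyclopentyl]-2-[(5R,6R)-5-bromo-6-(2-hydroxyethyl)-6-methylcyclohex-1-en-1-yl]ethan-1-one
Conditions: pyridinium p-toluenesulfonate (cat.), MeOH, 0 °C → rt
Reagents that add atoms: none
Why: Acid-catalysed methanolysis of the primary triethylsilyl ether should be far faster than that of the hindered secondary TBS ether (selective desilylation).

Step 21
Reactants: 39 primary alcohol
Product: 40 1-[(1S,3S,5R)-3-bromo-5-[(tert-butyldimethylsilyl)oxy]-1,2,2-trimethylcyclopentyl]-2-[(5R,6R)-5-bromo-6-(2-iodoethyl)-6-methylcyclohex-1-en-1-yl]ethan-1-one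
Conditions: I2, PPh3, imidazole, CH2Cl2, 0 °C
Reagents that add atoms: iodine, II
Why: Appel-type iodination through the alkoxyphosphonium salt should convert the unhindered primary alcohol into the iodide by SN2 displacement without touching the ketone or the secondary bromides.

Step 22
Reactants: 40 iodo ketone
Product: 41 5β-bromo-2β-[(1S,3S,5R)-3-bromo-5-[(tert-butyldimethylsilyl)oxy]-1,2,2-trimethylcyclopentyl]-4aβ-methyl-1,2,3,4,4a,5,6,7-octahydronaphthalen-2α-ol
Conditions: SmI2 (2.5 equiv), NiI2 (2 mol %), THF, 0 °C; aq. NH4Cl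
Reagents that add atoms: none
Why: In this Barbier cyclisation divalent samarium reduces the primary iodide, by far the most easily reduced halide present, and the alkylsamarium species should add to the C2 ketone through a chair-like six-membered transition state with the bulky cyclopentyl group equatorial and the oxygen axial on the α face, which closes ring A (C2–C3) and sets C2.

Step 23
Reactants: 41 octalinol
Product: 42 5β-bromo-2β-[(1S,3S,5R)-3-bromo-5-[(tert-butyldimethylsilyl)oxy]-1,2,2-trimethylcyclopentyl]-4aβ-methyldecahydronaphthalene-2α,8α,8aα-triol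
Conditions: OsO4 (5 mol %), 4-methylmorpholine 4-oxide, acetone/H2O, rt
Reagents that add atoms: osmium tetroxide, O=[Os](=O)(=O)=O; 4-methylmorpholine 4-oxide (terminal oxygen source), C[N+]1([O-])CCOCC1
Why: Catalytic syn-dihydroxylation should attack the trisubstituted C8=C8a alkene from the face opposite the adjacent axial C4a methyl group, which places the C8a hydroxyl α and gives the trans ring fusion, while the configuration of the secondary C8 carbinol is of no consequence.

Step 24
Reactants: 42 triol
Product: 43 5β-bromo-2β-[(1S,3S,5R)-3-bromo-5-[(tert-butyldimethylsilyl)oxy]-1,2,2-trimethylcyclopentyl]-2α,8aα-dihydroxy-4aβ-methyldecalin-8-one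
Conditions: (COCl)2, DMSO, CH2Cl2, −78 °C; Et3N, −78 → −20 °C
Reagents that add atoms: none
Why: Swern oxidation should convert only the secondary C8 alcohol into the ketone, since the tertiary hydroxyls cannot be oxidised, and the low temperature avoids an α-ketol shift.

Step 25
Reactants: 43 α-hydroxy ketone
Product: 44 5β-bromo-2β-[(1S,3S,5R)-3-bromo-5-[(tert-butyldimethylsilyl)oxy]-1,2,2-trimethylcyclopentyl]-4aβ,8α-dimethyldecahydronaphthalene-2α,8β,8aα-triol
Conditions: MeLi (6 equiv), CeCl3 (6 equiv), THF, −78 °C; aq. NH4Cl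
Reagents that add atoms: methyllithium, [Li]C
Why: In this 1,2-addition of a methylcerium reagent the axial approach to the C8 ketone is blocked by the syn-axial C4a methyl group, so the methyl group should enter equatorially (α) and leave the C8 hydroxyl axial (β), trans to the C8a hydroxyl.

Step 26
Reactants: 44 silyl ether of the target
Product: 45 5β-bromo-2β-[(1S,3S,5R)-3-bromo-5-hydroxy-1,2,2-trimethylcyclopentyl]-4aβ,8α-dimethyldecahydronaphthalene-2α,8β,8aα-triol (CNP0390567.2)
Conditions: HF·pyridine, pyridine, THF, 0 °C → rt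
Reagents that add atoms: none
Why: Buffered fluoride cleavage of the last silyl ether (desilylation) should leave the tertiary alcohols and the secondary bromides untouched and deliver the target.

Compound list
1 | 3-methylbut-2-en-1-ol | CC(C)=CCO | starting material
2 | propanoyl chloride | CCC(=O)Cl | starting material
3 | 3-methylbut-2-en-1-yl propanoate | CCC(=O)OCC=C(C)C | intermediate
4 | trimethyl({1-[(3-methylbut-2-en-1-yl)oxy]prop-1-en-1-yl}oxy)silane (silyl ketene acetal) | CC=C(OCC=C(C)C)O[Si](C)(C)C | intermediate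
5 | trimethylsilyl 2,3,3-trimethylpent-4-enoate | C=CC(C)(C)C(C)C(=O)O[Si](C)(C)C | intermediate
6 | 2,3,3-trimethylpent-4-enoic acid (racemic) | C=CC(C)(C)C(C)C(O)=O | intermediate
7 | tert-butyl 2,3,3-trimethylpent-4-enoate | C=CC(C)(C)C(C)C(=O)OC(C)(C)C | intermediate
8 | tert-butyl 2,3-dimethyl-3-(1,2,4-trioxolan-3-yl)butanoate (ozonide) | CC(C(=O)OC(C)(C)C)C(C)(C)C1OCOO1 | intermediate
9 | tert-butyl 2,3,3-trimethyl-4-oxobutanoate | CC(C(=O)OC(C)(C)C)C(C)(C)C=O | intermediate
10 | allylboronic acid pinacol ester | C=CCB1OC(C)(C)C(C)(C)O1 | starting material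
11 | tert-butyl (4R)-2,3,3-trimethyl-4-[(4,4,5,5-tetramethyl-1,3,2-dioxaborolan-2-yl)oxy]hept-6-enoate (borate ester) | CC(C(=O)OC(C)(C)C)C(C)(C)[C@H](OB1OC(C)(C)C(C)(C)O1)CC=C | intermediate
12 | tert-butyl (4R)-4-hydroxy-2,3,3-trimethylhept-6-enoate (both C2 epimers) | CC(C(=O)OC(C)(C)C)C(C)(C)[C@H](O)CC=C | intermediate
13 | tert-butyl (4R)-4-[(tert-butyldimethylsilyl)oxy]-2,3,3-trimethylhept-6-enoate | CC(C(=O)OC(C)(C)C)C(C)(C)[C@H](O[Si](C)(C)C(C)(C)C)CC=C | intermediate
14 | tert-butyldimethylsilyl (4R)-4-[(tert-butyldimethylsilyl)oxy]-2,3,3-trimethylhept-6-enoate | CC(C(=O)O[Si](C)(C)C(C)(C)C)C(C)(C)[C@H](O[Si](C)(C)C(C)(C)C)CC=C | intermediate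
15 | (4R)-4-[(tert-butyldimethylsilyl)oxy]-2,3,3-trimethylhept-6-enoic acid | OC(=O)C(C)C(C)(C)[C@H](O[Si](C)(C)C(C)(C)C)CC=C | intermediate
16 | (4R)-4-[(tert-butyldimethylsilyl)oxy]-2,3,3-trimethyl-5-(1,2,4-trioxolan-3-yl)pentanoic acid (ozonide) | OC(=O)C(C)C(C)(C)[C@H](O[Si](C)(C)C(C)(C)C)CC1OCOO1 | intermediate
17 | (4R)-4-[(tert-butyldimethylsilyl)oxy]-2,3,3-trimethyl-6-oxohexanoic acid (both C2 epimers) | OC(=O)C(C)C(C)(C)[C@H](O[Si](C)(C)C(C)(C)C)CC=O | intermediate
18 | 2-acyloxy-1-methylpyridinium iodide of acid 17 | C[n+]1ccccc1OC(=O)C(C)C(C)(C)[C@H](O[Si](C)(C)C(C)(C)C)CC=O.[I-] | intermediate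
19 | ammonium enolate of 17 on O-trimethylsilylquinidine (zwitterion) | COc1ccc2nccc([C@@H]([C@H]3C[C@@H]4CC[N+]3(C([O-])=C(C)C(C)(C)[C@H](O[Si](C)(C)C(C)(C)C)CC=O)C[C@@H]4C=C)O[Si](C)(C)C)c2c1 | intermediate
20 | ammonium aldolate with ring C closed (zwitterion) | COc1ccc2nccc([C@@H]([C@H]3C[C@@H]4CC[N+]3(C(=O)[C@]5(C)[C@H]([O-])C[C@@H](O[Si](C)(C)C(C)(C)C)C5(C)C)C[C@@H]4C=C)O[Si](C)(C)C)c2c1 | intermediate
21 | (1S,3R,5R)-3-[(tert-butyldimethylsilyl)oxy]-1,2,2-trimethyl-6-oxabicyclo[3.2.0]heptan-7-one | CC1(C)[C@H](O[Si](C)(C)C(C)(C)C)C[C@H]2OC(=O)[C@@]12C | intermediate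
22 | (1S,3R,5R)-3-hydroxy-1,2,2-trimethyl-6-oxabicyclo[3.2.0]heptan-7-one | CC1(C)[C@H](O)C[C@H]2OC(=O)[C@@]12C | intermediate
23 | (1S,3R,5R)-1,2,2-trimethyl-7-oxo-6-oxabicyclo[3.2.0]heptan-3-yl trifluoromethanesulfonate | CC1(C)[C@H](OS(=O)(=O)C(F)(F)F)C[C@H]2OC(=O)[C@@]12C | intermediate
24 | (1S,3S,5R)-3-bromo-1,2,2-trimethyl-6-oxabicyclo[3.2.0]heptan-7-one | CC1(C)[C@@H](Br)C[C@H]2OC(=O)[C@@]12C | intermediate
25 | 1-[(1S,3S,5R)-3-bromo-5-hydroxy-1,2,2-trimethylcyclopentyl]ethan-1-one | CC1(C)[C@@H](Br)C[C@@H](O)[C@@]1(C)C(C)=O | intermediate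
26 | 1-[(1S,3S,5R)-3-bromo-5-[(tert-butyldimethylsilyl)oxy]-1,2,2-trimethylcyclopentyl]ethan-1-one | CC1(C)[C@@H](Br)C[C@@H](O[Si](C)(C)C(C)(C)C)[C@@]1(C)C(C)=O | intermediate
27 | 2-methylcyclohexane-1,3-dione | CC1C(=O)CCCC1=O | starting material
28 | 3-bromoprop-1-ene | C=CCBr | starting material
29 | 2-methyl-2-(prop-2-en-1-yl)cyclohexane-1,3-dione | C=CCC1(C)C(=O)CCCC1=O | intermediate
30 | (2S,3S)-3-hydroxy-2-methyl-2-(prop-2-en-1-yl)cyclohexan-1-one | C=CC[C@@]1(C)[C@@H](O)CCCC1=O | intermediate
31 | (1S,2S)-2-methyl-3-oxo-2-(prop-2-en-1-yl)cyclohexyl trifluoromethanesulfonate | C=CC[C@@]1(C)[C@@H](OS(=O)(=O)C(F)(F)F)CCCC1=O | intermediate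
32 | (2R,3R)-3-bromo-2-methyl-2-(prop-2-en-1-yl)cyclohexan-1-one | C=CC[C@@]1(C)[C@H](Br)CCCC1=O | intermediate
33 | (5R,6R)-5-bromo-6-methyl-6-(prop-2-en-1-yl)cyclohex-1-en-1-yl trifluoromethanesulfonate | C=CC[C@@]1(C)[C@H](Br)CCC=C1OS(=O)(=O)C(F)(F)F | intermediate
34 | (5R,6R)-5-bromo-6-methyl-6-[(1,2,4-trioxolan-3-yl)methyl]cyclohex-1-en-1-yl trifluoromethanesulfonate (ozonide) | C1(C[C@@]2(C)[C@H](Br)CCC=C2OS(=O)(=O)C(F)(F)F)OCOO1 | intermediate
35 | (5R,6R)-5-bromo-6-methyl-6-(2-oxoethyl)cyclohex-1-en-1-yl trifluoromethanesulfonate | O=CC[C@@]1(C)[C@H](Br)CCC=C1OS(=O)(=O)C(F)(F)F | intermediate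
36 | 2-[(1R,6R)-6-bromo-1-methyl-2-(trifluoromethanesulfonyloxy)cyclohex-2-en-1-yl]ethan-1-ol | OCC[C@@]1(C)[C@H](Br)CCC=C1OS(=O)(=O)C(F)(F)F | intermediate
37 | (5R,6R)-5-bromo-6-methyl-6-[2-(triethylsilyloxy)ethyl]cyclohex-1-en-1-yl trifluoromethanesulfonate | CC[Si](CC)(CC)OCC[C@@]1(C)[C@H](Br)CCC=C1OS(=O)(=O)C(F)(F)F | intermediate
38 | 1-[(1S,3S,5R)-3-bromo-5-[(tert-butyldimethylsilyl)oxy]-1,2,2-trimethylcyclopentyl]-2-{(5R,6R)-5-bromo-6-methyl-6-[2-(triethylsilyloxy)ethyl]cyclohex-1-en-1-yl}ethan-1-one | CC1(C)[C@@H](Br)C[C@@H](O[Si](C)(C)C(C)(C)C)[C@@]1(C)C(=O)CC1=CCC[C@@H](Br)[C@]1(C)CCO[Si](CC)(CC)CC | intermediate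
39 | 1-[(1S,3S,5R)-3-bromo-5-[(tert-butyldimethylsilyl)oxy]-1,2,2-trimethylcyclopentyl]-2-[(5R,6R)-5-bromo-6-(2-hydroxyethyl)-6-methylcyclohex-1-en-1-yl]ethan-1-one | CC1(C)[C@@H](Br)C[C@@H](O[Si](C)(C)C(C)(C)C)[C@@]1(C)C(=O)CC1=CCC[C@@H](Br)[C@]1(C)CCO | intermediate
40 | 1-[(1S,3S,5R)-3-bromo-5-[(tert-butyldimethylsilyl)oxy]-1,2,2-trimethylcyclopentyl]-2-[(5R,6R)-5-bromo-6-(2-iodoethyl)-6-methylcyclohex-1-en-1-yl]ethan-1-one | CC1(C)[C@@H](Br)C[C@@H](O[Si](C)(C)C(C)(C)C)[C@@]1(C)C(=O)CC1=CCC[C@@H](Br)[C@]1(C)CCI | intermediate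
41 | 5β-bromo-2β-[(1S,3S,5R)-3-bromo-5-[(tert-butyldimethylsilyl)oxy]-1,2,2-trimethylcyclopentyl]-4aβ-methyl-1,2,3,4,4a,5,6,7-octahydronaphthalen-2α-ol | CC1(C)[C@@H](Br)C[C@@H](O[Si](C)(C)C(C)(C)C)[C@@]1(C)[C@]1(O)CC[C@@]2(C)[C@H](Br)CCC=C2C1 | intermediate
42 | 5β-bromo-2β-[(1S,3S,5R)-3-bromo-5-[(tert-butyldimethylsilyl)oxy]-1,2,2-trimethylcyclopentyl]-4aβ-methyldecahydronaphthalene-2α,8α,8aα-triol | CC1(C)[C@@H](Br)C[C@@H](O[Si](C)(C)C(C)(C)C)[C@@]1(C)[C@]1(O)CC[C@@]2(C)[C@H](Br)CC[C@@H](O)[C@]2(O)C1 | intermediate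
43 | 5β-bromo-2β-[(1S,3S,5R)-3-bromo-5-[(tert-butyldimethylsilyl)oxy]-1,2,2-trimethylcyclopentyl]-2α,8aα-dihydroxy-4aβ-methyldecalin-8-one | CC1(C)[C@@H](Br)C[C@@H](O[Si](C)(C)C(C)(C)C)[C@@]1(C)[C@]1(O)CC[C@@]2(C)[C@H](Br)CCC(=O)[C@]2(O)C1 | intermediate
44 | 5β-bromo-2β-[(1S,3S,5R)-3-bromo-5-[(tert-butyldimethylsilyl)oxy]-1,2,2-trimethylcyclopentyl]-4aβ,8α-dimethyldecahydronaphthalene-2α,8β,8aα-triol | CC1(C)[C@@H](Br)C[C@@H](O[Si](C)(C)C(C)(C)C)[C@@]1(C)[C@]1(O)CC[C@@]2(C)[C@H](Br)CC[C@](C)(O)[C@]2(O)C1 | intermediate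
45 | CNP0390567.2: 5β-bromo-2β-[(1S,3S,5R)-3-bromo-5-hydroxy-1,2,2-trimethylcyclopentyl]-4aβ,8α-dimethyldecahydronaphthalene-2α,8β,8aα-triol | CC1(C)[C@@H](Br)C[C@@H](O)[C@@]1(C)[C@]1(O)CC[C@@]2(C)[C@H](Br)CC[C@](C)(O)[C@]2(O)C1 | target

Total step count: 26. Longest linear sequence: 20 steps (steps 1–12, then 19–26); the ring B branch (steps 13–18) joins at step 19.

Steps most likely to fail

1. Step 8 (key step). The α-branched acylammonium ion may enolise too slowly, so that the aldehyde condenses intermolecularly or the activated acid is consumed as anhydride, and the alkaloid may fail to override the C3' silyloxy centre, which would give the C1'/C5' pair on the wrong face. Fallback: the same two bonds are made in separate stages with a thioester. Setting out from acid 15, benzenethiol with DCC and DMAP should give the S-phenyl thioester F1, and ozonolysis (O3, then PPh3) the aldehyde thioester F2. Soft enolisation with MgBr2·OEt2 and iPr2NEt in CH2Cl2 (direct thioester aldol) should close ring C to the β-hydroxy thioester F3, of which the isomer with hydroxyl and thioester cis is separated. Activation of the thioester with AgO2CCF3 should then transfer the acyl group to the neighbouring hydroxyl, and the route is rejoined at lactone 21.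

2. Step 10. Ionisation of the neopentylic triflate 23, with methyl migration from C2' or loss of triflic acid towards C4', may outrun backside attack of bromide on the lactone face. Fallback: the preformed sulfonate is given up, and alcohol 22 is deoxybrominated in one stage by the Appel reaction (CBr4, PBu3, toluene, 60 °C). Bromide then collapses onto the alkoxyphosphonium bromide F4 within an ion pair in a non-polar medium, which should favour inversion over ionisation, and the route is rejoined at bromo lactone 24.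

3. Step 19. Reductive elimination from the hindered alkenyl(enolato)palladium species may be slow, so that the triflate is merely reduced, and the amide base may remove HBr from the secondary bromides at 50 °C. Fallback: the enolate is made without strong base as a zinc enolate. Setting out from ketone 26, LiN(SiMe3)2 and Me3SiCl at −78 °C should give the silyl enol ether F5, and N-bromosuccinimide the α-bromo ketone F6. Zn dust in THF should then give the bromozinc enolate F7 (Reformatsky reagent), which is cross-coupled with triflate 37 under Pd(PPh3)4 catalysis (Negishi-type coupling of a zinc enolate), and the route is rejoined at ketone 38.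

Further compounds
F1 | step 8 | S-phenyl (4R)-4-[(tert-butyldimethylsilyl)oxy]-2,3,3-trimethylhept-6-enethioate | O=C(Sc1ccccc1)C(C)C(C)(C)[C@H](O[Si](C)(C)C(C)(C)C)CC=C
F2 | step 8 | S-phenyl (4R)-4-[(tert-butyldimethylsilyl)oxy]-2,3,3-trimethyl-6-oxohexanethioate | O=C(Sc1ccccc1)C(C)C(C)(C)[C@H](O[Si](C)(C)C(C)(C)C)CC=O
F3 | step 8 | S-phenyl (1S,3R,5R)-3-[(tert-butyldimethylsilyl)oxy]-5-hydroxy-1,2,2-trimethylcyclopentane-1-carbothioate | CC1(C)[C@H](O[Si](C)(C)C(C)(C)C)C[C@@H](O)[C@@]1(C)C(=O)Sc1ccccc1
F4 | step 10 | tributyl{[(1S,3R,5R)-1,2,2-trimethyl-7-oxo-6-oxabicyclo[3.2.0]heptan-3-yl]oxy}phosphonium bromide | CC1(C)[C@H](O[P+](CCCC)(CCCC)CCCC)C[C@H]2OC(=O)[C@@]12C.[Br-]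
F5 | step 19 | {[1-[(1S,3S,5R)-3-bromo-5-[(tert-butyldimethylsilyl)oxy]-1,2,2-trimethylcyclopentyl]ethenyl]oxy}trimethylsilane | CC1(C)[C@@H](Br)C[C@@H](O[Si](C)(C)C(C)(C)C)[C@@]1(C)C(=C)O[Si](C)(C)C
F6 | step 19 | 2-bromo-1-[(1S,3S,5R)-3-bromo-5-[(tert-butyldimethylsilyl)oxy]-1,2,2-trimethylcyclopentyl]ethan-1-one | CC1(C)[C@@H](Br)C[C@@H](O[Si](C)(C)C(C)(C)C)[C@@]1(C)C(=O)CBr
F7 | step 19 | bromozinc enolate of ketone 26 | CC1(C)[C@@H](Br)C[C@@H](O[Si](C)(C)C(C)(C)C)[C@@]1(C)C(=C)O[Zn]Br
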